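What does this flask hold at 8.0 d, and which move at that time still brings L?

the same everywhere: X 0.80 M; J 1.05 equiv

| flask | D | remark | time |
|---|---|---|---|
| Saturday's | 0.1 mol% | the very flask that is asked about, followed so far |  |
| Friday's | 0.15 mol% | run made earlier |  |
| flask | 0.1 mol% |  | 8.0 d |

| Saturday's: time / h | Saturday's: L / % | Friday's: time / h | Friday's: L / % |
|---|---|---|---|
| 40.0 | 29.8 | 2.00 | 7.9 |
| 72.0 | 32.4 | 6.00 | 19.0 |
| 120 | 33.1 | 12.0 | 25.9 |
| 144 | 32.4 | 20.0 | 33.6 |

(each reading ± 0.5 percentage points)

- alpha: at 8.0 d take out 90% of the L then present, then wait 4.0 d
- theta: at 8.0 d add D, 100% of the amount charged, then wait 4.0 d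
- beta: at 8.0 d add J, 50.0% of the amount charged, then wait 4.0 d
- eta: change nothing and wait 4.0 d more

- L, in percent of the X first charged, at 8.0 d
- which option adds most L ("none" when 2 percentage points or less is all one gets) (alpha / theta / beta / eta / none)
- L present, with what was taken out counted in, in percent of the X first charged, after alpha
- L present, with what was taken out counted in, in percent of the X first charged, after eta

- L taken out counts as made
- additions bring no volume worth counting

A first estimate takes the late readings of Saturday's flask as they stand: their mean, 32.6%, is taken for the L at 8.0 d. The objection is that this flat line may mean something has run out, so the balance of the limiting reagent has to be written. That reagent is X, and each X that goes takes one J with it. If L is what X turns into, Saturday's flask still holds about 67.4% of its X and a like share of its J, so neither has run out.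

A second objection is a ceiling set by equilibrium, or a brake from L itself. But Friday's flask, with the same charges and 0.15 mol% of D against 0.1 mol%, climbed from 25.9% to 33.6% in 8.00 h, above Saturday's level and still moving. The two flasks differ in D, so the stall reads as D dying. Waiting, taking L out or adding J should then leave L at the same level, with anything taken out counted in, and theta is the move to reckon.

The easy guess is that fresh D repeats the same fraction of conversion. The balance objects: [J] − [X] keeps its small charged value, so [J] falls along with [X]. A rate proportional to [X][J][D] therefore falls roughly as [X] squared, and what grows in step with the working time of D is the reciprocal of [X], not its logarithm. Saturday's stall gives 0.484 for the reach of a charge of D, that is, the ratio of X charged to X left at the stall, less one. If new D lives as the first did, an equal charge adds the same reach again. X left is then one over one plus both reaches, which makes L 49.2%, a gain of 17 percentage points.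

The forecast gave 32.7% at 8.0 d, 32.9% after alpha, 32.7% after eta and theta as the best move, holding that “Fresh D should repeat the conversion on the remaining 67% of X”, for about 20 points where the reckoning above has 17 points. The flask gives 32.5% at 8.0 d, 32.5% after alpha, 32.5% after eta and theta as best, with 13 points added against 0 points for alpha, 0 points for beta and 0 points for eta.

    L + D ⇌ G + D, rate k1*[D]*[L] forward; the back reaction follows from the equilibrium constant (K = 1.20, k = 0.160 M⁻¹ min⁻¹)
    D → Q (k = 9.60 × 10⁻⁴ min⁻¹)
    X + J + D → L + D, rate k3*[X]*[J]*[D]/(1 + ([X]/sat3)) (2.00 M, k = 1.00 M⁻² min⁻¹)

In this flask D passes to Q with a half-life of 12 h by that reaction alone, shorter than the 49 h that J shows by its reaction with X at 9.17 h, and at 96.0 h D stands at 0.397% of the catalyst charged, with X at 65.2% of its charge, J at 66.8% of its own charge and G at 2.38% of the X charged. The reach read on Saturday's flask put theta at 17 points against the 13 points obtained, which is over the mark of 2 points, and multiplied by 1.50 for Friday's loading it gives 42.1% of L, where the run with Friday's loading stands at 8.0 d at 40.7%.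

(The readings come from a simulation with made-up constants; scatter was added.)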